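The eta run differed from its neighbour, the beta run, in the reagent charge, so that was the first setting I turned by hand.

| setting | beta | delta | eta | zeta |
|---|---|---|---|---|
| starting material | 0.800 M | 2.40 M | 0.800 M | 1.60 M |
| reagent | 1.20 M | 1.20 M | 1.80 M | 0.400 M |
| time |  |  |  | 17 h |

- beta run (time / h: [starting material] / M): 2.8: 0.302; 5.7: 0.166; 8.5: 0.117; 11: 0.085; 14: 0.056; 17: 0.044
- delta run (time / h: [starting material] / M): 2.8: 0.506; 5.7: 0.250; 8.5: 0.162; 11: 0.110; 14: 0.074; 17: 0.065
- eta run (time / h: [starting material] / M): 2.8: 0.267; 5.7: 0.137; 8.5: 0.090; 11: 0.055; 14: 0.033; 17: 0.021

(each reading ± 0.006 M)

- Overall: starting material + reagent -> target.
- Constant volume, constant temperature.
- "The second partner" is reagent.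
- An order is taken over about fifteen percent of the charge, up and down.

* the power of [reagent] that the first rate follows, about the charge of the beta run; measure it at two percent of starting material made into target
* the power of [starting material] that the first rate follows, about the charge of the beta run; measure it at two percent of starting material made into target (one fixed amount of target, the same in the runs compared)
* starting material in the zeta run at 17 h, as a share of the starting material charged
* which of these the readings show (two substrates go astray together / the two partners rest in a complex / the second partner pairs with itself / the product reacts on with the second partner / the product binds the second partner)

More reagent should lower the share of starting material left, and it did: at 2.8 h the eta run held 33.4% of its charge and the beta run 37.7%, a modest gap.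

More starting material at equal reagent should also lower that share if two molecules of it can meet. The delta run held 21.1% at that time, less than the beta run. The reagent charged in the delta run, 1.20 M, was less than the 2.33 M of starting material that had reacted there by 17 h, so some starting material went without reagent.

I therefore took two routes. The reciprocal of the starting material then climbs each hour by a steady self constant, plus a target constant times reagent times that reciprocal. I compared the climbs up to 2.8 h, using the mean reciprocal over that stretch, first eta against beta and then delta:

target constant = 0.0881 M⁻¹ h⁻¹

self constant = 0.430 M⁻¹ h⁻¹

The target constant is target made per hour for each molar of starting material and of reagent. In the zeta run I treated the reagent route as a correction, holding reagent at its charge and using the mean reciprocal of the share left, which is one plus half the self climb: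

self climb of the reciprocal share = 11.7

reagent correction = 4.11

share left in zeta = 5.95%

Counting the first rate as target made, it goes as the target constant times both charges, so I expected the first power of each.

The forecast gave 0.26 for reagent, 1.74 for starting material and 5.6% left in zeta, with two substrates go astray together. It read the first rate “as starting-material loss”, where I counted target made.

    starting material ⇌ intermediate, settled at all times (0.1680)
    intermediate + reagent → target (0.6804 M⁻¹ h⁻¹)
    2 starting material → homo dimer (0.2509 M⁻¹ h⁻¹)

The flask gave orders of 1.1 in reagent and 1.0 in starting material, 6.14% left in the zeta run, and two substrates go astray together. Target formed at 0.13 M h⁻¹ in the eta run against 0.086 M h⁻¹ in the beta run, a ratio of 1.5. For the delta run, the target constant times its charges gives 0.254 M h⁻¹, and the rate there, once the same amount of target had been made, was 0.26 M h⁻¹.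

The earlier runs and the new flask are calculated with made-up constants; the scatter is artificial.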